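Readings and results were generated by integration with constants of no real substance, noise included.

Late in the ash run Q falls and L rises, from 95.6% and 4.0% at 15.0 min to 60.7% and 41.1% at 120 min, so we start from that step.

| flask | E | temperature | remark | time |
|---|---|---|---|---|
| elm | 0.25 M | −25 °C | run made earlier |  |
| ash | 0.52 M | 0 °C | run made earlier |  |
| autumn | 0.85 M |  | at 20 °C until 15 min, from then on at −20 °C | 80 min |
| winter | 0.40 M |  | at −20 °C throughout | 80 min |

| run | time / min | Q / % | L / % |
|---|---|---|---|
| elm | 25.0 | 14.7 | 0 |
| elm | 80.0 | 48.0 | 0.1 |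
| elm | 150 | 86.6 | 0.4 |
| elm | 180 | 97.9 | 2.5 |
| elm | 300 | 96.7 | 3.1 |
| elm | 360 | 95.7 | 4.3 |
| ash | 8.00 | 55.3 | 1.0 |
| ash | 15.0 | 95.6 | 4.0 |
| ash | 20.0 | 92.8 | 6.5 |
| ash | 40.0 | 84.3 | 16.0 |
| ash | 60.0 | 75.8 | 23.7 |
| ash | 120 | 60.7 | 41.1 |

(scatter of a reading: 0.5 percentage points)

- given per volume of solution although it is solid: E
- steps under discussion: G -> Q; E <-> G; Q <-> L
- at the start none of E is in solution
- what has only dissolved of E counts as not reacted

- the flask that ends with the higher share of Q in all that became Q or L, or "neither" when 2 percentage points or less lies between them (autumn / winter / neither)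
- share of Q in all that became Q or L, autumn
- share of Q in all that became Q or L, winter

Let kf be the forward constant of Q -> L and kr the backward one, so L gains kf·Q − kr·L per minute. We go round. Ignoring the way back, the ash stretch from 15.0 min to 40.0 min reads kf = 0.00534 min⁻¹. Put into the stretch from 60.0 min to 120 min, that reads kr = 0.00229 min⁻¹. Put back, it raises kf to 0.00559 min⁻¹.

In the elm run L stays small, so L at the end over the area under Q against time reads kf = 1.64 × 10⁻⁴ min⁻¹. Together these give θ = 9570 K, the activation energy of the forward step over the gas constant.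

So kf is 0.0610 min⁻¹ at 20 °C and 3.51 × 10⁻⁴ min⁻¹ at −20 °C, and autumn's hot stretch counts far more. Counting autumn's Q as present throughout those 15 min, we get 40.1% with no way back and 48.6% with the ash ratio kf/kr. Both count Q from the first minute, but Q is made during that stretch, so we take them as low marks for autumn.

We take winter's Q to rise steadily, zero-order, as in elm. Its mean age is then half the time, which gives 98.6%.

The forecast names winter, with 50% for autumn and 98.7% for winter, “assuming K roughly constant”.

Autumn ends at 62.2% and winter at 98.7%, so winter is higher.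

    G → Q, rate k1*[G]/(1 + ([G]/sat1)) (5.26 mM, k = 66.7 min⁻¹, Ea = 73.0 kJ mol⁻¹)
    E ⇌ G, rate k2*(cs2 - [G]) while solid is left; crystals form when [G] > cs2 (solubility = 0.580 M, k = 0.168 min⁻¹)
    Q ⇌ L (K = 1.02, k = 0.0642 min⁻¹, Ea = 81.0 kJ mol⁻¹, ΔH = −15.0 kJ mol⁻¹)
    (constants at 20 °C)

In autumn the forward half-life of Q to L, the way back not counted, is 11 min at 20 °C, and θ gave 11.4 min. At the end of winter, Q stands at 59.6%. The constant from θ, times the area under a steady rise of Q to that amount over 80 min, gives L of 0.837% for winter at the end, and winter then holds L of 0.804%.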